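3 questions stand on one flask, and that flask is the alpha run continued, so we already hold part of its curve.

the same everywhere: J 0.020 M (fed, over 4.0 min)

| flask | L | remark | time | volume of the second phase over the first |
|---|---|---|---|---|
| alpha | 0.014 M | the very flask that is asked about, followed so far; the fed solution adds 0.10 times the starting volume |  |  |
| theta | 0.028 M | run made earlier; the fed solution adds 0.10 times the starting volume |  |  |
| flask | 0.0140 M | the fed solution adds 0.10 times the starting volume | 1.5 h | 0.25 |

| run | time / min | X / % |
|---|---|---|
| alpha | 1.50 | 2.0 |
| alpha | 4.00 | 10.1 |
| alpha | 8.00 | 11.9 |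
| alpha | 20.0 | 10.7 |
| alpha | 50.0 | 6.6 |
| theta | 1.50 | 5.1 |
| theta | 5.00 | 19.9 |
| theta | 12.0 | 17.5 |
| theta | 30.0 | 9.8 |
| theta | 90.0 | 3.8 |

(readings scatter by 1 percentage point)

- when, up to 1.5 h, the flask holds most X
- the amount of X, in percent of the J charged, at that time
- the first time at which X reaches 3.8%, in the same percent, in min

- charges are per starting volume, the dose included; the dosed solution carries all of it
- in the second phase: L; everything else is in the first
- charges count per volume of the first phase; a concentration in a rate is the amount of a species over the volume of its own phase; every rate counts per litre of the first phase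
- the earlier runs hold the two phases in the same ratio of volumes as the flask asked about
- percentages count the whole charge, also what has not yet gone in

Write x for X as a fraction of the J charged. One pair of numbers looks contradictory: theta, with twice the L of alpha, reaches the higher reading, 19.9% against 11.9%, yet its x falls away sooner. If the fall obeys dx/dt = −λx, then x = x₀·exp(−λt), so a pair of readings gives λ. We call this the fall constant, a pseudo-first-order constant, and alpha gives 0.0161 min⁻¹. Theta gives 0.0322 min⁻¹, twice as much. But these two pairs cover unlike windows, and theta's later pair gives 0.0158 min⁻¹, about the same as alpha's. So the contradiction clears: theta's quicker fall is read over its first window, and in its later window the two runs fall at like rates. With a scatter of 1 percentage point on each reading, these pairs do not show that L changes the fall constant. Our reckoning from alpha's peak reading, with alpha's constant, gives 3.18% at the end of the flask.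

The forecast gives 0.115 h, 12.4% and 2.1 min. It differs from us on the tail: “The later fall looks second order in X”. Its peak lies within 1 point of alpha's reading.

The flask gives 0.110 h, 12.6% and 1.99 min.

    Q ⇌ L, rate k1*([Q] - [L]/K1) per volume of the first phase (partition coefficient = 4.20, kL = 0.310 min⁻¹)
    J + Q ⇌ X (K = 38.0 M⁻¹, k = 47.0 M⁻¹ min⁻¹)
    Q + X → Z (k = 11.0 M⁻¹ min⁻¹)
    X ⇌ D (K = 0.640, k = 0.0520 min⁻¹)

From the flask's best, the fall constant reckons 3.29% at 1.50 h, and the flask holds 4.76%, a factor of 1.45 above the reckoning. The neighbouring flask is charged with 0.080 M of J and peaks at 7.10%. Lending it the flask's span, the same constant reckons 1.85%. That neighbouring flask ends at 2.65%, a factor of 1.43 above its reckoning.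

(The earlier runs and the new flask stem from a simulated flask from invented constants; scatter was added.)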